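The data are calculated on assumed constants, and the scatter is random.

A leftover opens this problem: over its later readings the west run has used 47.9% of its G and X and the east run 61.7%, though E was charged at 2.10 and 3.30 of the G and X together.

common to all: G 0.25 M; X 0.25 M; J 2.8 mol%
- west: E 4.2 equiv; run made earlier
- east: E 6.6 equiv; run made earlier
- flask: E 3.00 equiv; time 20 h

| run | time / h | G / % | Z / % | X / % |
|---|---|---|---|---|
| west | 1.00 | 20.8 | 34.9 | 29.0 |
| west | 3.00 | 25.7 | 37.6 | 27.4 |
| west | 6.00 | 26.9 | 34.0 | 26.5 |
| west | 8.00 | 25.0 | 37.5 | 26.4 |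
| west | 12.0 | 26.6 | 35.6 | 24.8 |
| west | 15.0 | 26.8 | 36.8 | 25.4 |
| east | 1.00 | 13.3 | 45.8 | 24.2 |
| east | 3.00 | 18.2 | 45.8 | 21.0 |
| east | 6.00 | 19.3 | 46.5 | 20.5 |
| east | 8.00 | 19.1 | 46.8 | 18.7 |
| east | 12.0 | 20.6 | 44.6 | 20.0 |
| east | 15.0 | 18.1 | 45.3 | 17.0 |

(readings scatter by 1 percentage point)

- J is single-handed; G and X are mirror images of each other, charged as a racemate, each of them at the stated concentration

* share of the G and X together used up at 20 h
* Z at 20 h, in percent of the G and X together charged
* X at 20 h, in percent of the G and X together charged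

This reckoning assumes that G and X stay about equal, and that E decays by itself besides reacting with them. Dividing the two rates removes time: if the levelling-off marks the end of E, then E charged, as a fraction of the charge, equals the conversion plus W times the logarithm of the inverse of the fraction left. W is the waste charge, the E lost per unit of that logarithm at this loading of J. West gives 2.49 and east 2.80, so W is about 2.64. With 1.50 charged, substitution gives a conversion of 35.6%, with X at 32.2%.

The forecast differs: 39.8%, Z 29.3%, X 29.9%, from runs that “behave as an equilibrium, not a kinetic resolution”.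

The flask gives 37.0%, Z 29.0%, X 31.5%.

    E + J + G → J + Z (k = 0.210 /M²/s)
    E + J + X → J + L (k = 0.0450 /M²/s)
    G ⇌ X (k = 1.50 × 10⁻⁴ /s)
    E → Q (k = 0.00100 /s)

The flask's E, the limiting reagent, stands at 0% of its charge at 20.0 h, less than the 63% of G, and conversion still reads 37.0% at 200 h. Its own W comes to 2.45. For the neighbour with 7.50 equiv of E, the same W and substitution give 69.2%. That neighbour gives 66.4%, with its E at 0%.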